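## Structural features

- The target is a diarylmethane with no stereocentre. A 3-methylisocoumarin (ring B = benzo ring C4a–C8a; ring C = pyranone C1, O2, C3, C4) is joined through one CH2 at C5 to a tetrasubstituted benzene (ring A: C1' bridge, C2' OMe, C4' OH, C6' CH2OMe).
- The difficulty is regiochemical. Ring B is pentasubstituted (only C7–H is left), and C5 sits between C6–OH and the peri C4–H. The bridge joins two di-ortho-substituted carbons.
- On each ring only one of two resorcinol-type oxygens is methylated (8-OMe with 6-OH; 2'-OMe with 4'-OH).
- Fragile groups: the enol lactone (opened by base), the electron-rich para-hydroxybenzyl linkage (ionised by strong acid or oxidants), the benzylic methyl ether and two free phenols.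
- The key step exploits the alternating pattern of ring B: acyl carbon C1 on C8a, O on C8, H on C7, O on C6, carbon on C5, carbon on C4a. Read as an open chain, C6 and C4a are carbonyl carbons and C5 is the methine between them, where a benzyl group can be put on by enolate alkylation. C1, C8a, C8(OMe), C7 and C6 are atom for atom C2, C3, C4(OMe), C5 and C6 of 4-methoxy-2-pyrone, which already has the 8-OMe/6-O differentiation.
- Ring A carries the same code (bridge carbon = former pyrone C2 carbonyl, C2'–OMe = pyrone C4–OMe, C4'–OH = pyrone C6–O), so both benzene rings can be grown from the same pyrone.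

## Logic of the disconnections

**16 ⇒ 14.** The lactone bond O2–C1 is cut and the C3 carbonyl is re-masked as a dioxolane (through 15). Ring C is the enol lactone of a keto ester, and the ketone must stay masked while ring B is made. The gain is small: one ring and one protecting group. The forward step must hydrolyse the ketal and close the enol lactone in acid without ionising the bridge.

**14 ⇒ 11 (key).** The C4a–C8a bond is cut and ring B is dismantled completely, back through 13 and 12 to a 2-pyrone. In one sentence: ring B does not exist until the end and is made by methoxide opening and aldol re-closure of a 6-(1-benzyl-2-oxoalkyl)-4-methoxy-2-pyrone. The gain is large: a pentasubstituted benzene with two differentiated oxygens and a crowded benzyl group becomes a monosubstituted heterocycle with one sp3 methine. The forward step must make the aldol closure win over Claisen closure and over retro-Claisen cleavage, with only one ketone offered to the nucleophile.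

**11 ⇒ 10 + 8.** The C5–CH2 bridge bond is cut. At this stage it is an sp3–sp3 bond alpha to a ketone and to the pyrone, so the two halves are joined by enolate alkylation and no aromatic C–H has to be selected on either ring. The forward step needs C-alkylation of an ambident enolate with a labile, electron-rich benzylic bromide.

**10 ⇒ 1 + 9.** The C5–C4a bond is cut (acylation of the 6-methyl anion). This brings in C4a, C4, C3 and the methyl group in one piece with the C3 ketone already masked. The ester must be acylated without being enolised.

**8 ⇒ 7 ⇒ 6 ⇒ 5.** These are functional-group changes: C–Br from C–OH, C–OH from the ester, O–Si from O–H. The bridge carbon is the ester carbon of 5. The phenol protecting group must survive hydride and enolate chemistry and fall off in the methoxide of the key step.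

**5 ⇒ 3.** The C1'–C6' bond of ring A is cut by the same ring transformation (through 4). It sets the contiguous CH2OMe / carboxyl / OMe array and the 2'-OMe/4'-OH differentiation without any aromatic substitution. The aldol mode must again win over the Claisen mode.

**3 ⇒ 1 + 2.** The bond between the former pyrone methyl carbon and the methoxyacetyl carbonyl is cut (acylation of the 6-methyl anion), which leaves two commercial compounds.

## Other disconnections considered

**Alternative 1:** This is the first plan that comes to mind. The cut is the C5–CH2 bridge bond between two finished arenes. The forward key step is an acid-promoted Friedel–Crafts benzylation of 6-hydroxy-8-methoxy-3-methylisocoumarin A1 with the para-hydroxybenzylic alcohol A2 through its para-quinone methide.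
- A1 has two nucleophilic positions. C7 lies between both oxygen substituents and is unhindered; C5 is peri to C4–H. Attack at C7 and double benzylation are therefore expected to compete.
- A2 has nucleophilic positions of its own (ortho to its OH) and would oligomerise.
- A1 and A2 must each still be made with a defined mono-O-methyl pattern. The chosen plan sets that pattern and the bridge bond by connectivity, with no arene substitution.

**Alternative 2:** The same bond is cut as an sp2–sp3 cross-coupling. The forward key step is a Suzuki–Miyaura coupling of the 5-bromoisocoumarin A3 with the benzylic pinacol boronate A4 under Pd(PPh3)4 (zerovalent palladium).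
- A3 needs C5-selective bromination of A1 against C7, so the regiochemical problem is only moved.
- The benzylic boronate of an electron-rich ring is prone to protodeboronation.
- The coupling joins two di-ortho-substituted carbons and needs phenol protection.
- Both rings must still be built and functionalised separately, so the route is longer.

**Alternative 3:** Ring C is closed at carbon, with cuts at C4–C4a and O2–C3. The forward key step is a carboxylate-directed C–H activation and oxidative annulation of the benzoic acid A5 with propyne, catalysed by [Cp*RhCl2]2 (trivalent rhodium) with Cu(OAc)2 (divalent copper) as oxidant.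
- The only free ortho C–H of A5 lies between the carboxyl group and the bulky benzyl group.
- Insertion of propyne with the methyl on C3 is weakly controlled, and a terminal alkyne can divert to alkynylation.
- The copper oxidant is a poor match for two free electron-rich phenols.
- A5 already contains the hard C5–CH2 bond and the oxygen pattern, so this key step would not address the real difficulty.

Key step: step 8

## Route

Remark: the target is achiral. Compounds 11–13 carry one stereocentre that is formed racemic and erased in step 8. Compounds 1, 2 and 9 are commercial.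

Step 1
Reactants: 1 4-methoxy-6-methyl-2H-pyran-2-one; 2 methyl methoxyacetate
Product: 3 4-methoxy-6-(3-methoxy-2-oxopropyl)-2H-pyran-2-one
Conditions: 1 (2.1 equiv), LiN(SiMe3)2 (2.1 equiv), THF, −78 °C; 2 (1.0 equiv), −78 → −30 °C; AcOH
Reagents that add atoms: none
Why: Lateral deprotonation of the 6-methyl group gives a vinylogous ester enolate that is acylated by the ester (Claisen-type condensation); the second equivalent of the anion deprotonates the more acidic product, which stops a second addition and leaves no free amide base to enolise 2, and the excess of 1 is recovered.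

Step 2
Reactants: 3 4-methoxy-6-(3-methoxy-2-oxopropyl)-2H-pyran-2-one
Product: 5 methyl 4-hydroxy-2-methoxy-6-(methoxymethyl)benzoate, via ring-opened enol-ether diketo ester 4 (not isolated)
Conditions: NaOMe (3 equiv), MeOH, 0 → 40 °C; then 1 M HCl to pH 3
Reagents that add atoms: sodium methoxide, C[O-].[Na+]
Why: Methoxide opens the pyrone at C2 to 4, whose dienolate closes by aldol condensation of C2 onto the C7 ketone and aromatises (biomimetic aldol aromatisation of a pyrone-masked triketo ester). The pyrone methoxy group becomes the 2-OMe and the carbon of the former ring oxygen the free 4-OH, so the two oxygens are differentiated by connectivity. In a non-chelating alkoxide medium the ketone should be a better acceptor than the vinylogous-carbonate ester, which disfavours the Claisen mode.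

Step 3
Reactants: 5 methyl 4-hydroxy-2-methoxy-6-(methoxymethyl)benzoate
Product: 6 methyl 4-[(tert-butyldimethylsilyl)oxy]-2-methoxy-6-(methoxymethyl)benzoate
Conditions: tBuMe2SiCl (1.2 equiv), imidazole (2.5 equiv), DMF, 23 °C
Reagents that add atoms: tert-butyldimethylsilyl chloride, CC(C)(C)[Si](C)(C)Cl
Why: Standard silylation of the only OH group; the aryl silyl ether should tolerate hydride and enolate chemistry and is meant to be cleaved by methoxide in step 8, so no separate deprotection is needed.

Step 4
Reactants: 6 methyl 4-[(tert-butyldimethylsilyl)oxy]-2-methoxy-6-(methoxymethyl)benzoate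
Product: 7 {4-[(tert-butyldimethylsilyl)oxy]-2-methoxy-6-(methoxymethyl)phenyl}methanol
Conditions: iBu2AlH (2.5 equiv), CH2Cl2, −78 → 0 °C; aq. KNaC4H4O6 (potassium sodium tartrate)
Reagents that add atoms: none
Why: Hydride reduction of the hindered ester to the benzylic alcohol; the silyl ether and the benzylic methyl ether are inert, and the former pyrone carbonyl carbon becomes the future bridge carbon.

Step 5
Reactants: 7 {4-[(tert-butyldimethylsilyl)oxy]-2-methoxy-6-(methoxymethyl)phenyl}methanol
Product: 8 {[4-(bromomethyl)-3-methoxy-5-(methoxymethyl)phenyl]oxy}(tert-butyl)dimethylsilane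
Conditions: CBr4 (1.2 equiv), PPh3 (1.2 equiv), CH2Cl2, −20 → 0 °C; filtered through a short silica plug and used at once
Reagents that add atoms: carbon tetrabromide, BrC(Br)(Br)Br
Why: Appel bromination under neutral conditions converts the benzylic alcohol into the bromide without touching the silyl ether; the electron-rich bromide is not stored.

Step 6
Reactants: 1 4-methoxy-6-methyl-2H-pyran-2-one; 9 ethyl 2-(2-methyl-1,3-dioxolan-2-yl)acetate
Product: 10 4-methoxy-6-[3-(2-methyl-1,3-dioxolan-2-yl)-2-oxopropyl]-2H-pyran-2-one
Conditions: 1 (2.1 equiv), LiN(SiMe3)2 (2.1 equiv), THF, −78 °C; 9 (1.0 equiv), −78 → −30 °C; AcOH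
Reagents that add atoms: none
Why: Same Claisen-type acylation of the lithiated 6-methyl group as in step 1; the ester delivers C4a, C4, C3 and the methyl group with the C3 ketone already masked, and the absence of free amide base should keep 9 from being enolised.

Step 7
Reactants: 10 4-methoxy-6-[3-(2-methyl-1,3-dioxolan-2-yl)-2-oxopropyl]-2H-pyran-2-one; 8 {[4-(bromomethyl)-3-methoxy-5-(methoxymethyl)phenyl]oxy}(tert-butyl)dimethylsilane
Product: 11 6-[1-{4-[(tert-butyldimethylsilyl)oxy]-2-methoxy-6-(methoxymethyl)phenyl}-4-(2-methyl-1,3-dioxolan-2-yl)-3-oxobutan-2-yl]-4-methoxy-2H-pyran-2-one (racemic)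
Conditions: NaH (1.05 equiv), THF, 0 °C; then 8 (1.1 equiv), 0 → 23 °C
Reagents that add atoms: none
Why: The CH2 between the pyrone and the ketone is the only strongly acidic position of 10; its sodium enolate should be alkylated at carbon by the soft benzylic bromide (SN2 alkylation of a stabilised enolate), which forms the C5–CH2 bond of the target. The new stereocentre is formed racemic and disappears in step 8.

Step 8
Reactants: 11 6-[1-{4-[(tert-butyldimethylsilyl)oxy]-2-methoxy-6-(methoxymethyl)phenyl}-4-(2-methyl-1,3-dioxolan-2-yl)-3-oxobutan-2-yl]-4-methoxy-2H-pyran-2-one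
Product: 14 methyl 4-hydroxy-3-{[4-hydroxy-2-methoxy-6-(methoxymethyl)phenyl]methyl}-6-methoxy-2-[(2-methyl-1,3-dioxolan-2-yl)methyl]benzoate, via desilylated pyrone 12 (not isolated), via ring-opened enol-ether diketo ester 13 (not isolated)
Conditions: NaOMe (4 equiv), MeOH, 0 → 40 °C; then AcOH to pH 5
Reagents that add atoms: sodium methoxide, C[O-].[Na+]
Why: Methoxide first cleaves the aryl silyl ether (12) and then adds to the lactone carbonyl (pyrone C2), opening the ring to the (2E)-3-methoxy-5,7-dioxo-2-enoate 13. Deprotonation of 13 at C4 gives a dienolate that is nucleophilic at C2 (the former pyrone C3); C2 adds to the C7 ketone, water is lost and the C5 ketone enolises, so ring B forms irreversibly with the new bond C8a–C4a (isocoumarin numbering). The closest known reaction type is the biomimetic aldol aromatisation of β-polyketo esters and of 6-(2-oxoalkyl)-4-methoxy-2-pyrones to resorcylates, the same reaction as in step 2. The one ring closed is a carbocycle, closed in the 6-(enolendo)-exo-trig aldol mode followed by dehydration. No stereocentre is created, and the one of 11 is destroyed. The step needs aldol closure C2→C7 to win over Claisen closure C6→C1 and over closure C8→C3: the ester is a vinylogous carbonate and a poor acceptor, Claisen closure would give a quaternary C6 in a triketone that cannot aromatise and reverts, the dioxolane leaves C7 as the only ketone in a 1,6-relation to a nucleophilic carbon, and C8 is not deprotonated while the 5,7-dicarbonyl unit carries the charge. The substitution pattern follows from connectivity alone: the pyrone OMe becomes 8-OMe, the pyrone C6 oxygen the free 6-OH, the branch carbon becomes C5 with its benzyl group, and the masked acetonyl arm sits on C4a next to the ester.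

Step 9
Reactants: 14 methyl 4-hydroxy-3-{[4-hydroxy-2-methoxy-6-(methoxymethyl)phenyl]methyl}-6-methoxy-2-[(2-methyl-1,3-dioxolan-2-yl)methyl]benzoate
Product: 16 6-hydroxy-5-{[4-hydroxy-2-methoxy-6-(methoxymethyl)phenyl]methyl}-8-methoxy-3-methyl-1H-isochromen-1-one, via methyl ketone 15 (not isolated)
Conditions: 2 M HCl/THF (1:4), 40 °C; then TsOH·H2O (0.1 equiv), toluene, 70 °C
Reagents that add atoms: water, O
Why: Aqueous acid hydrolyses the dioxolane to the methyl ketone 15, and acid-catalysed enol lactonisation (attack of the enol or hydrate oxygen on the ortho ester with loss of methanol) gives the conjugated 3-methylisocoumarin. The CH2OMe group is meta to both oxygens of ring A and should not ionise, and the mild acid is chosen to leave the diarylmethane intact.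

## Compound list

1 | 4-methoxy-6-methyl-2H-pyran-2-one | COc1cc(C)oc(=O)c1 | starting material
2 | methyl methoxyacetate | COCC(=O)OC | starting material
3 | 4-methoxy-6-(3-methoxy-2-oxopropyl)-2H-pyran-2-one | COCC(=O)Cc1cc(OC)cc(=O)o1 | intermediate
4 | methyl (2E)-3,8-dimethoxy-5,7-dioxooct-2-enoate (not isolated) | COC(=O)/C=C(/OC)CC(=O)CC(=O)COC | intermediate
5 | methyl 4-hydroxy-2-methoxy-6-(methoxymethyl)benzoate | COCc1cc(O)cc(OC)c1C(=O)OC | intermediate
6 | methyl 4-[(tert-butyldimethylsilyl)oxy]-2-methoxy-6-(methoxymethyl)benzoate | COCc1cc(O[Si](C)(C)C(C)(C)C)cc(OC)c1C(=O)OC | intermediate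
7 | {4-[(tert-butyldimethylsilyl)oxy]-2-methoxy-6-(methoxymethyl)phenyl}methanol | COCc1cc(O[Si](C)(C)C(C)(C)C)cc(OC)c1CO | intermediate
8 | {[4-(bromomethyl)-3-methoxy-5-(methoxymethyl)phenyl]oxy}(tert-butyl)dimethylsilane | COCc1cc(O[Si](C)(C)C(C)(C)C)cc(OC)c1CBr | intermediate
9 | ethyl 2-(2-methyl-1,3-dioxolan-2-yl)acetate | CCOC(=O)CC1(C)OCCO1 | starting material
10 | 4-methoxy-6-[3-(2-methyl-1,3-dioxolan-2-yl)-2-oxopropyl]-2H-pyran-2-one | COc1cc(CC(=O)CC2(C)OCCO2)oc(=O)c1 | intermediate
11 | 6-[1-{4-[(tert-butyldimethylsilyl)oxy]-2-methoxy-6-(methoxymethyl)phenyl}-4-(2-methyl-1,3-dioxolan-2-yl)-3-oxobutan-2-yl]-4-methoxy-2H-pyran-2-one (racemic) | COCc1cc(O[Si](C)(C)C(C)(C)C)cc(OC)c1CC(C(=O)CC1(C)OCCO1)c1cc(OC)cc(=O)o1 | intermediate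
12 | 6-[1-[4-hydroxy-2-methoxy-6-(methoxymethyl)phenyl]-4-(2-methyl-1,3-dioxolan-2-yl)-3-oxobutan-2-yl]-4-methoxy-2H-pyran-2-one (racemic, not isolated) | COCc1cc(O)cc(OC)c1CC(C(=O)CC1(C)OCCO1)c1cc(OC)cc(=O)o1 | intermediate
13 | methyl (2E)-6-{[4-hydroxy-2-methoxy-6-(methoxymethyl)phenyl]methyl}-3-methoxy-8-(2-methyl-1,3-dioxolan-2-yl)-5,7-dioxooct-2-enoate (racemic, not isolated) | COC(=O)/C=C(/OC)CC(=O)C(Cc1c(COC)cc(O)cc1OC)C(=O)CC1(C)OCCO1 | intermediate
14 | methyl 4-hydroxy-3-{[4-hydroxy-2-methoxy-6-(methoxymethyl)phenyl]methyl}-6-methoxy-2-[(2-methyl-1,3-dioxolan-2-yl)methyl]benzoate | COCc1cc(O)cc(OC)c1Cc1c(O)cc(OC)c(C(=O)OC)c1CC1(C)OCCO1 | intermediate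
15 | methyl 4-hydroxy-3-{[4-hydroxy-2-methoxy-6-(methoxymethyl)phenyl]methyl}-6-methoxy-2-(2-oxopropyl)benzoate (not isolated) | COCc1cc(O)cc(OC)c1Cc1c(O)cc(OC)c(C(=O)OC)c1CC(C)=O | intermediate
16 | 6-hydroxy-5-{[4-hydroxy-2-methoxy-6-(methoxymethyl)phenyl]methyl}-8-methoxy-3-methyl-1H-isochromen-1-one | COCc1cc(O)cc(OC)c1Cc1c(O)cc(OC)c2c(=O)oc(C)cc12 | target

## Step count and least certain steps

Total: 9 steps. Longest linear sequence: 8 steps (steps 1, 2, 3, 4, 5, 7, 8, 9); steps 6 and 7 join the second branch.

**Step 8 (key).** Methoxide may cleave the branched β-dicarbonyl unit by retro-Claisen attack before the ring closes, because the substituted methine is less acidic and less protected as its enolate. The aldol at the hindered C7 ketone may also be slow enough for Claisen closure followed by deacylation to drain material.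
The fallback changes the manifold from ester to free acid, sets out from 11 and returns at 16. LiOH (aq. THF, 0 °C) removes the silyl group and opens the pyrone hydrolytically to the ring-opened enol-ether diketo acid F1, whose carboxylate is no acyl acceptor, so the Claisen channel is deleted. Buffering to pH 6–7 lets the acid cyclise by the classical triketo-acid aldol to the benzoic acid F2 at a pH where alkoxide cleavage plays no part. Aqueous HCl in THF then hydrolyses the ketal to the keto acid F3, which cyclodehydrates through its lactol to 16 more readily than the ester 15.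

**Step 7.** The ambident enolate may be alkylated at oxygen or twice, or substitution at the di-ortho-substituted benzylic carbon may be slower than ionisation of 8.
The fallback reverses the order in which the two bonds at C5 are made, sets out from 1 and 8 and returns at 11. The lithiated 6-methyl group of 1 (LiN(SiMe3)2, THF, −78 °C), a stronger and purely carbon-centred nucleophile, is alkylated with 8 to the 6-(2-arylethyl)pyrone F4. F4 is then deprotonated at the CH2 next to the pyrone and acylated with 9 under the conditions of step 6, with recovery of the excess F4, to give 11.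

**Step 5.** The bromide may decompose on formation or handling by ionisation to a para-quinone-methide-type cation, followed by loss of silicon and oligomerisation.
The fallback avoids any benzylic halide, sets out from 7 and returns at 11. Oxidation with MnO2 (CH2Cl2) gives the aldehyde F5. Knoevenagel condensation of F5 with 10 (piperidinium acetate, EtOH) gives the alkylidene compound F6, which is reduced in the same flask by hydride transfer from diethyl 2,6-dimethyl-1,4-dihydropyridine-3,5-dicarboxylate (reductive alkylation of an active methylene compound) to 11.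

**Step 2.** Claisen closure of the diketone carbon (C6 of 4) onto the ester would here give an aromatic acylphloroglucinol ether and could compete with the aldol mode.
The fallback again removes the acyl acceptor, sets out from 3 and returns at 5. Aqueous KOH opens the pyrone to the ring-opened enol-ether diketo acid F7, which can only close by aldol. Adjusting to pH 6–7 gives the benzoic acid F8, kept cold to avoid decarboxylation. Me3SiCHN2 in toluene/MeOH then esterifies the carboxyl group selectively to 5.

## Further compounds

F1 | step 8 | (2E)-6-{[4-hydroxy-2-methoxy-6-(methoxymethyl)phenyl]methyl}-3-methoxy-8-(2-methyl-1,3-dioxolan-2-yl)-5,7-dioxooct-2-enoic acid (racemic) | OC(=O)/C=C(/OC)CC(=O)C(Cc1c(COC)cc(O)cc1OC)C(=O)CC1(C)OCCO1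
F2 | step 8 | 4-hydroxy-3-{[4-hydroxy-2-methoxy-6-(methoxymethyl)phenyl]methyl}-6-methoxy-2-[(2-methyl-1,3-dioxolan-2-yl)methyl]benzoic acid | COCc1cc(O)cc(OC)c1Cc1c(O)cc(OC)c(C(=O)O)c1CC1(C)OCCO1
F3 | step 8 | 4-hydroxy-3-{[4-hydroxy-2-methoxy-6-(methoxymethyl)phenyl]methyl}-6-methoxy-2-(2-oxopropyl)benzoic acid | COCc1cc(O)cc(OC)c1Cc1c(O)cc(OC)c(C(=O)O)c1CC(C)=O
F4 | step 7 | 6-(2-{4-[(tert-butyldimethylsilyl)oxy]-2-methoxy-6-(methoxymethyl)phenyl}ethyl)-4-methoxy-2H-pyran-2-one | COCc1cc(O[Si](C)(C)C(C)(C)C)cc(OC)c1CCc1cc(OC)cc(=O)o1
F5 | step 5 | 4-[(tert-butyldimethylsilyl)oxy]-2-methoxy-6-(methoxymethyl)benzaldehyde | COCc1cc(O[Si](C)(C)C(C)(C)C)cc(OC)c1C=O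
F6 | step 5 | 6-[1-{4-[(tert-butyldimethylsilyl)oxy]-2-methoxy-6-(methoxymethyl)phenyl}-4-(2-methyl-1,3-dioxolan-2-yl)-3-oxobut-1-en-2-yl]-4-methoxy-2H-pyran-2-one (E/Z mixture) | COCc1cc(O[Si](C)(C)C(C)(C)C)cc(OC)c1C=C(C(=O)CC1(C)OCCO1)c1cc(OC)cc(=O)o1
F7 | step 2 | (2E)-3,8-dimethoxy-5,7-dioxooct-2-enoic acid | OC(=O)/C=C(/OC)CC(=O)CC(=O)COC
F8 | step 2 | 4-hydroxy-2-methoxy-6-(methoxymethyl)benzoic acid | COCc1cc(O)cc(OC)c1C(=O)O
A1 | alternative 1 | 6-hydroxy-8-methoxy-3-methyl-1H-isochromen-1-one | COc1cc(O)cc2cc(C)oc(=O)c12
A2 | alternative 1 | 4-(hydroxymethyl)-3-methoxy-5-(methoxymethyl)phenol | COCc1cc(O)cc(OC)c1CO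
A3 | alternative 2 | 5-bromo-6-hydroxy-8-methoxy-3-methyl-1H-isochromen-1-one | COc1cc(O)c(Br)c2cc(C)oc(=O)c12
A4 | alternative 2 | tert-butyl{[3-methoxy-5-(methoxymethyl)-4-[(4,4,5,5-tetramethyl-1,3,2-dioxaborolan-2-yl)methyl]phenyl]oxy}dimethylsilane | COCc1cc(O[Si](C)(C)C(C)(C)C)cc(OC)c1CB1OC(C)(C)C(C)(C)O1
A5 | alternative 3 | 4-hydroxy-3-{[4-hydroxy-2-methoxy-6-(methoxymethyl)phenyl]methyl}-6-methoxybenzoic acid | COCc1cc(O)cc(OC)c1Cc1cc(C(=O)O)c(OC)cc1O
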